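The cis-decalin is cut at C9–C10 (numbered as a labdane: carbinol C3, quaternary C4, ring fusion C5/C10, methylene on C8, pyranone on C11 off C9). An intramolecular Heck reaction sends a C9 alkenyl iodide, tethered through C8–C6 to C5 of a carvone-derived ring A, across the trisubstituted C1=C10 alkene of that ring, the feature exploited. In one operation ring B closes, the quaternary C10 forms with its methyl cis to 5-H, and a C8 ketone flanked by a C9 exocyclic methylene (C11) is left to accept the pyrone. The precursor is an α-iodo vinyl ketone on a cyclohexene that already holds C3, C4 and C5.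

Key step: step 17

Remark: atoms carry labdane numbers throughout and β means the face of ring A that bears the C3 oxygen; hydroxypyrone 29 is assumed not purchasable and is made in step 18; carbinols 15 and 23 are used as epimer mixtures because the carbinol carbon becomes trigonal in the next step.

Step 1
Reactants: 1 3-methylbutane-1,3-diol
Product: 2 4-iodo-2-methylbutan-2-ol
Conditions: PPh3, I2, imidazole, CH2Cl2, 0 °C to rt
Reagents that add atoms: iodine, SMILES II
Why: Appel-type iodination converts only the primary hydroxyl, because the tertiary carbinol cannot be displaced through an alkoxyphosphonium at a comparable rate.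

Step 2
Reactants: 2 4-iodo-2-methylbutan-2-ol
Product: 3 triethyl[(4-iodo-2-methylbutan-2-yl)oxy]silane
Conditions: Et3SiOTf, 2,6-lutidine, CH2Cl2, −78 to 0 °C
Reagents that add atoms: triethylsilyl trifluoromethanesulfonate, SMILES CC[Si](CC)(CC)OS(=O)(=O)C(F)(F)F
Why: Silyl triflate silylation with a hindered pyridine base is the standard way to cap a tertiary alcohol, and the primary iodide is inert to it.

Step 3
Reactants: 4 (S)-carvone; 3 triethyl[(4-iodo-2-methylbutan-2-yl)oxy]silane
Product: 6 trans-6-alkylcarvone, via carvone lithium enolate 5 (not isolated)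
Conditions: LiN(i-Pr)2, THF, −78 °C; then 3, DMPU, −78 to 0 °C
Reagents that add atoms: none
Why: Kinetic α′-deprotonation of the enone and SN2 enolate alkylation by the primary iodide in the presence of a polar cosolvent should place the chain trans to the isopropenyl group, although this centre is enolized again in step 4 and its configuration does not matter.

Step 4
Reactants: 6 trans-6-alkylcarvone
Product: 8 6-alkyl-6-methylcarvone, via tetrasubstituted lithium enolate 7 (not isolated)
Conditions: LiN(i-Pr)2, THF, −78 to −30 °C; then MeI, −78 to 0 °C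
Reagents that add atoms: iodomethane, SMILES CI
Why: Enolate alkylation under 1,2-induction, in which the small electrophile should enter the tetrasubstituted α′-enolate opposite the neighbouring isopropenyl group, sets the quaternary C4 with its methyl trans and its chain cis to the future C3 oxygen.

Step 5
Reactants: 8 6-alkyl-6-methylcarvone
Product: 10 C3 acetate enone, via methoxy hydroperoxide 9 (not isolated)
Conditions: O3, CH2Cl2/MeOH, −78 °C; then Ac2O, Et3N, DMAP, 0 °C to rt
Reagents that add atoms: ozone, SMILES [O-][O+]=O; methanol, SMILES CO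
Why: Ozone should attack the electron-rich 1,1-disubstituted alkene before the enone, and the peracetate of the resulting α-methoxy hydroperoxide undergoes Criegee rearrangement with migration of the ring carbon and retention at C3, while the quaternary C4 blocks β-elimination of the acetate.

Step 6
Reactants: 10 C3 acetate enone
Product: 11 C3 hydroxy enone
Conditions: K2CO3 (cat.), MeOH, 0 °C
Reagents that add atoms: none
Why: Carbonate-catalysed transesterification removes the acetate at low temperature, and because C4 carries no hydrogen the β-hydroxy ketone can neither eliminate nor epimerize there.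

Step 7
Reactants: 11 C3 hydroxy enone
Product: 12 C3 TBS ether enone
Conditions: t-BuMe2SiOTf, 2,6-lutidine, CH2Cl2, −78 to 0 °C
Reagents that add atoms: tert-butyldimethylsilyl trifluoromethanesulfonate, SMILES CC(C)(C)[Si](C)(C)OS(=O)(=O)C(F)(F)F
Why: Silyl triflate silylation reaches the hindered secondary alcohol and gives an ether that outlasts the triethylsilyl group, so the two oxygens can be released in order at the end.

Step 8
Reactants: 12 C3 TBS ether enone; 13 2-(2-bromoethyl)-1,3-dioxolane
Product: 15 tertiary allylic alcohol, via dioxolanylethylmagnesium bromide 14 (not isolated)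
Conditions: 13, Mg, THF, 25 °C; then CeCl3, 12, THF, −78 to 0 °C
Reagents that add atoms: none
Why: Grignard 1,2-addition promoted by CeCl3 should suppress conjugate addition and reduction at the hindered enone carbonyl, and either C5 epimer serves because C5 becomes trigonal in step 9.

Step 9
Reactants: 15 tertiary allylic alcohol
Product: 16 transposed C1 enone
Conditions: [C5H5NH][CrO3Cl] (pyridinium chlorochromate), 4 Å sieves, CH2Cl2, rt
Reagents that add atoms: pyridinium chlorochromate, SMILES [O-][Cr](=O)(=O)Cl.c1cc[nH+]cc1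
Why: In the Babler–Dauben oxidative transposition the tertiary allylic chromate ester shifts to C1 by a [3,3] rearrangement and is oxidized there, which moves the carbonyl to C1 and leaves the tether on the alkene carbon C5.

Step 10
Reactants: 16 transposed C1 enone
Product: 17 C1 allylic alcohol
Conditions: NaBH4, CeCl3·7H2O, MeOH, −40 to 0 °C
Reagents that add atoms: none
Why: Luche 1,2-reduction should deliver hydride to C1 opposite the C3 silyloxy group, as in the reduction of carvone to cis-carveol, so the new carbinol is 1β and cis to the C3 oxygen.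

Step 11
Reactants: 17 C1 allylic alcohol
Product: 18 C1 allylic formate
Conditions: AcOCHO, pyridine, CH2Cl2, 0 °C
Reagents that add atoms: acetic formic anhydride, SMILES CC(=O)OC=O
Why: Acylation of a secondary allylic alcohol by the mixed anhydride transfers the formyl group because its carbonyl is much the more electrophilic.

Step 12
Reactants: 18 C1 allylic formate
Product: 19 ring A acetal
Conditions: Pd(acac)2 (5 mol %), n-Bu3P (5 mol %), THF, reflux
Reagents that add atoms: none
Why: In this palladium-catalysed hydrogenolysis of an allylic formate, zerovalent palladium ionizes the 1β-formate with inversion, loss of CO2 leaves a palladium hydride on the α face, and hydride passes to the more substituted allyl terminus C5 from that face, which sets 5α-H (trans to the C3 oxygen and the C4 chain) and returns the alkene to C1=C10.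

Step 13
Reactants: 19 ring A acetal
Product: 21 ring A aldehyde, via collidinium acetal salt 20 (not isolated)
Conditions: Et3SiOTf, 2,4,6-collidine, CH2Cl2, 0 °C; then H2O, rt
Reagents that add atoms: water, SMILES O
Why: Silyl triflate and collidine open the aldehyde acetal to a pyridinium-type salt that water hydrolyses, an acid-free acetal cleavage that leaves both silyl ethers and the trisubstituted alkene alone.

Step 14
Reactants: 21 ring A aldehyde; 22 vinylmagnesium bromide
Product: 23 C8 allylic alcohol
Conditions: CH2=CHMgBr, THF, −78 to 0 °C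
Reagents that add atoms: none
Why: Grignard 1,2-addition to the aldehyde, the only electrophile present, gives C8 carbinol epimers that converge on oxidation.

Step 15
Reactants: 23 C8 allylic alcohol
Product: 24 vinyl ketone
Conditions: Dess–Martin periodinane, NaHCO3, CH2Cl2, 0 °C to rt
Reagents that add atoms: none
Why: Dess–Martin oxidation of the secondary allylic alcohol is buffered and non-basic, so the sensitive vinyl ketone should not polymerize.

Step 16
Reactants: 24 vinyl ketone
Product: 25 α-iodoenone (Heck precursor)
Conditions: I2, pyridine, CH2Cl2, 0 °C to rt, dark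
Reagents that add atoms: iodine, SMILES II
Why: In this pyridine-mediated α-iodination of an enone, pyridine adds reversibly to the unsubstituted β-carbon (Baylis–Hillman-type), the enolate is iodinated and pyridine is expelled, while the isolated ring alkene can only form a reversible iodonium.

Step 17
Reactants: 25 α-iodoenone (Heck precursor)
Product: 26 decalin enone (Heck product)
Conditions: Pd(OAc)2 (10 mol %), PPh3 (30 mol %), Ag2CO3 (2 equiv), MeCN, 65 °C
Reagents that add atoms: none
Why: Zerovalent palladium, formed from Pd(OAc)2 and PPh3, inserts into the activated C9–I bond, the alkenylpalladium adds syn across the C1=C10 alkene with C9 bonding to C10 and palladium to C1, and syn β-hydride elimination, which can only use a hydrogen on C2 because C10 is now quaternary, releases the C1=C2 alkene. The closest known reaction type is the intramolecular Heck cyclization of alkenyl halides onto trisubstituted cycloalkenes, which gives quaternary carbons in cis-fused bicycles. Ring B closes in the 6-exo-trig mode. The new stereocentre C10 is controlled by C5: the three-atom tether reaches only the β face of the alkene, on which it stands, so C9 and C6 become cis on ring A and the C10 methyl is α, cis to 5-H. The step needs 6-exo over 7-endo closure, which the short tether secures, and it needs the alkene to stay at C1=C2, which holds because the hydrogen on C3 is anti to palladium and Ag2CO3 removes iodide and acid so that the palladium hydride does not add back. The electron-poor iodoenone should add to palladium at moderate temperature, and the product keeps the C8 ketone and C9 methylene needed for step 19.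

Step 18
Reactants: 27 dimethyl 3-oxopentanedioate
Product: 29 hydroxypyrone ester, via dimethyl 2-acetyl-3-oxopentanedioate 28 (not isolated)
Conditions: MgCl2, pyridine, AcCl, CH2Cl2, 0 °C to rt; crude, then DBU (cat.), toluene, 110 °C
Reagents that add atoms: acetyl chloride, SMILES CC(Cl)=O
Why: Magnesium-mediated soft-enolization C-acylation of the 1,3-dicarbonyl followed by lactonization of the acetyl enol oxygen onto the distal ester is a known route to 6-alkyl-4-hydroxy-2-pyranone-5-carboxylates.

Step 19
Reactants: 26 decalin enone (Heck product); 29 hydroxypyrone ester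
Product: 30 C11 pyrone adduct
Conditions: 29 (1.3 equiv), Et3N (0.2 equiv), MeCN, 25 to 40 °C
Reagents that add atoms: none
Why: Amine-catalysed Michael addition of the acidic ring CH of 29 to the unhindered C11 terminus of the exocyclic enone leaves C9 epimerizable next to the ketone, and both axial protonation and equilibration should give 9α-H (C11 β, trans to the C10 methyl) because ring B avoids the conformer with the quaternary C4 axial and in the other conformer C11 is equatorial only in this epimer.

Step 20
Reactants: 30 C11 pyrone adduct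
Product: 31 methoxypyranone ketone
Conditions: MeOTf (1.5 equiv), CH2Cl2, 0 °C to rt; aq. NaHCO3
Reagents that add atoms: methyl trifluoromethanesulfonate, SMILES COS(=O)(=O)C(F)(F)F
Why: O-Alkylation of the neutral 4-hydroxy-2-pyranone by methyl triflate should occur at the lactone carbonyl oxygen, the 4-hydroxyl being held in a hydrogen bond to the neighbouring ester, and loss of that proton gives the 2-methoxy-4-pyranone, a product to which any cyclic hemiketal tautomer of 30 would also open.

Step 21
Reactants: 31 methoxypyranone ketone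
Product: 32 saturated C8 ketone
Conditions: H2 (1 atm), Pd/C, EtOAc, rt
Reagents that add atoms: none
Why: Heterogeneous hydrogenation should reduce only the cis-disubstituted C1=C2 alkene, since the fully substituted pyranone ring and the ketone are inert at this pressure, and the neutral conditions leave C9 untouched.

Step 22
Reactants: 32 saturated C8 ketone
Product: 33 C8 methylene bis-silyl ether
Conditions: Zn, CH2Br2, TiCl4, THF/CH2Cl2, 0 °C to rt
Reagents that add atoms: dibromomethane, SMILES BrCBr
Why: Takai–Lombardo methylenation uses a non-basic zinc–titanium methylene reagent that converts hindered, enolizable ketones without epimerizing the α-carbon C9 and does not attack ester or pyranone carbonyls.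

Step 23
Reactants: 33 C8 methylene bis-silyl ether
Product: 34 tertiary alcohol
Conditions: PPTS (0.2 equiv), MeOH/CH2Cl2, 0 °C to rt
Reagents that add atoms: none
Why: Mild acid methanolysis should cleave the triethylsilyl ether much faster than the tert-butyldimethylsilyl ether on the neopentyl C3 carbinol, so only the tertiary alcohol is freed.

Step 24
Reactants: 34 tertiary alcohol
Product: 35 tertiary formate
Conditions: AcOCHO, pyridine, DMAP (0.2 equiv), CH2Cl2, 0 °C to rt
Reagents that add atoms: acetic formic anhydride, SMILES CC(=O)OC=O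
Why: Formylation by the mixed anhydride under nucleophilic catalysis reaches tertiary alcohols, and the only other hydroxyl is still silylated.

Step 25
Reactants: 35 tertiary formate
Product: 36 CNP0292250.1 (target)
Conditions: HF·pyridine, pyridine, THF, 0 °C to rt
Reagents that add atoms: none
Why: Desilylation by buffered HF·pyridine is neither basic nor nucleophilic toward acyl groups, so the formate, the methyl ester, the methoxypyranone and the exocyclic alkene should survive.

Compound list
1 | 3-methylbutane-1,3-diol | CC(C)(O)CCO | starting material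
2 | 4-iodo-2-methylbutan-2-ol | CC(C)(O)CCI | intermediate
3 | triethyl[(4-iodo-2-methylbutan-2-yl)oxy]silane | CC[Si](CC)(CC)OC(C)(C)CCI | intermediate
4 | (S)-carvone | CC1=CC[C@@H](CC1=O)C(C)=C | starting material
5 | carvone lithium enolate (kinetic α′-enolate) | CC1=CC[C@@H](C=C1O[Li])C(C)=C | intermediate
6 | trans-6-alkylcarvone: (S)-carvone with the 3-methyl-3-(triethylsilyloxy)butyl chain on the α′-carbon, trans to isopropenyl | O=C1[C@H](CCC(C)(C)O[Si](CC)(CC)CC)[C@@H](C(C)=C)CC=C1C | intermediate
7 | tetrasubstituted lithium enolate of 6 | [Li]OC1=C(CCC(C)(C)O[Si](CC)(CC)CC)[C@@H](C(C)=C)CC=C1C | intermediate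
8 | 6-alkyl-6-methylcarvone: quaternary α′-carbon with methyl trans and chain cis to isopropenyl | O=C1[C@@](C)(CCC(C)(C)O[Si](CC)(CC)CC)[C@@H](C(C)=C)CC=C1C | intermediate
9 | methoxy hydroperoxide: isopropenyl of 8 converted to C(CH3)(OCH3)OOH, epimers at that carbon | O=C1[C@@](C)(CCC(C)(C)O[Si](CC)(CC)CC)[C@@H](C(C)(OC)OO)CC=C1C | intermediate
10 | C3 acetate enone: 3β-acetoxy, 4α-methyl, 4β-chain, C5 ketone, C1=C10 alkene | O=C1[C@@](C)(CCC(C)(C)O[Si](CC)(CC)CC)[C@@H](OC(C)=O)CC=C1C | intermediate
11 | C3 hydroxy enone: 3β-hydroxy analogue of 10 | O=C1[C@@](C)(CCC(C)(C)O[Si](CC)(CC)CC)[C@@H](O)CC=C1C | intermediate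
12 | C3 TBS ether enone: 3β-tert-butyldimethylsilyloxy analogue of 10 | O=C1[C@@](C)(CCC(C)(C)O[Si](CC)(CC)CC)[C@@H](O[Si](C)(C)C(C)(C)C)CC=C1C | intermediate
13 | 2-(2-bromoethyl)-1,3-dioxolane | BrCCC1OCCO1 | starting material
14 | dioxolanylethylmagnesium bromide: [2-(1,3-dioxolan-2-yl)ethyl]magnesium bromide | Br[Mg]CCC1OCCO1 | intermediate
15 | tertiary allylic alcohol: C5 carbinol bearing the dioxolanylethyl tether, C5 epimers | OC1(CCC2OCCO2)[C@@](C)(CCC(C)(C)O[Si](CC)(CC)CC)[C@@H](O[Si](C)(C)C(C)(C)C)CC=C1C | intermediate
16 | transposed C1 enone: C1 ketone, C5=C10 alkene with the tether on C5 and methyl on C10 | CC1=C(CCC2OCCO2)[C@@](C)(CCC(C)(C)O[Si](CC)(CC)CC)[C@@H](O[Si](C)(C)C(C)(C)C)CC1=O | intermediate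
17 | C1 allylic alcohol: 1β-hydroxy, cis to the 3β-silyloxy group | CC1=C(CCC2OCCO2)[C@@](C)(CCC(C)(C)O[Si](CC)(CC)CC)[C@@H](O[Si](C)(C)C(C)(C)C)C[C@H]1O | intermediate
18 | C1 allylic formate: 1β-formyloxy analogue of 17 | CC1=C(CCC2OCCO2)[C@@](C)(CCC(C)(C)O[Si](CC)(CC)CC)[C@@H](O[Si](C)(C)C(C)(C)C)C[C@H]1OC=O | intermediate
19 | ring A acetal: C1=C10 cyclohexene, 5α-H with the β dioxolanylethyl tether, 4α-methyl, 4β-chain, 3β-OTBS | O1CCOC1CC[C@H]2[C@@](C)(CCC(C)(C)O[Si](CC)(CC)CC)[C@@H](O[Si](C)(C)C(C)(C)C)CC=C2C | intermediate
20 | collidinium acetal salt: C8 bearing 2,4,6-trimethylpyridinium and 2-(triethylsilyloxy)ethoxy groups, triflate counter-ion, C8 epimers | CC[Si](CC)(CC)OCCOC(CC[C@H]1[C@@](C)(CCC(C)(C)O[Si](CC)(CC)CC)[C@@H](O[Si](C)(C)C(C)(C)C)CC=C1C)[n+]1c(C)cc(C)cc1C.[O-]S(=O)(=O)C(F)(F)F | intermediate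
21 | ring A aldehyde: C8 aldehyde of 19 | O=CCC[C@H]1[C@@](C)(CCC(C)(C)O[Si](CC)(CC)CC)[C@@H](O[Si](C)(C)C(C)(C)C)CC=C1C | intermediate
22 | vinylmagnesium bromide | C=C[Mg]Br | starting material
23 | C8 allylic alcohol: vinyl carbinol, C8 epimers | C=CC(O)CC[C@H]1[C@@](C)(CCC(C)(C)O[Si](CC)(CC)CC)[C@@H](O[Si](C)(C)C(C)(C)C)CC=C1C | intermediate
24 | vinyl ketone: C8 ketone with C9=C11 vinyl group | C=CC(=O)CC[C@H]1[C@@](C)(CCC(C)(C)O[Si](CC)(CC)CC)[C@@H](O[Si](C)(C)C(C)(C)C)CC=C1C | intermediate
25 | α-iodoenone (Heck precursor): 9-iodo vinyl ketone tethered to C5 of the ring A cyclohexene | C=C(I)C(=O)CC[C@H]1[C@@](C)(CCC(C)(C)O[Si](CC)(CC)CC)[C@@H](O[Si](C)(C)C(C)(C)C)CC=C1C | intermediate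
26 | decalin enone (Heck product): cis-decalin, C8 ketone, C9 exocyclic methylene, C1=C2 alkene, 10α-methyl, 5α-H, 3β-OTBS, 4α-methyl, 4β-chain | O=C1CC[C@H]2[C@@](C)(CCC(C)(C)O[Si](CC)(CC)CC)[C@@H](O[Si](C)(C)C(C)(C)C)C=C[C@@]2(C)C1=C | intermediate
27 | dimethyl 3-oxopentanedioate | COC(=O)CC(=O)CC(=O)OC | starting material
28 | dimethyl 2-acetyl-3-oxopentanedioate | COC(=O)CC(=O)C(C(C)=O)C(=O)OC | intermediate
29 | hydroxypyrone ester: methyl 4-hydroxy-2-methyl-6-oxo-6H-pyran-3-carboxylate | COC(=O)C1=C(C)OC(=O)C=C1O | intermediate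
30 | C11 pyrone adduct: C8 ketone, 9α-H, C11 linked to the hydroxypyranone, C1=C2 alkene | O=C1CC[C@H]2[C@@](C)(CCC(C)(C)O[Si](CC)(CC)CC)[C@@H](O[Si](C)(C)C(C)(C)C)C=C[C@@]2(C)[C@H]1CC1=C(O)C(C(=O)OC)=C(C)OC1=O | intermediate
31 | methoxypyranone ketone: 2-methoxy-4-pyranone analogue of 30 | O=C1CC[C@H]2[C@@](C)(CCC(C)(C)O[Si](CC)(CC)CC)[C@@H](O[Si](C)(C)C(C)(C)C)C=C[C@@]2(C)[C@H]1Cc1c(OC)oc(C)c(C(=O)OC)c1=O | intermediate
32 | saturated C8 ketone: C1–C2 saturated analogue of 31 | O=C1CC[C@H]2[C@@](C)(CCC(C)(C)O[Si](CC)(CC)CC)[C@@H](O[Si](C)(C)C(C)(C)C)CC[C@@]2(C)[C@H]1Cc1c(OC)oc(C)c(C(=O)OC)c1=O | intermediate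
33 | C8 methylene bis-silyl ether | C=C1CC[C@H]2[C@@](C)(CCC(C)(C)O[Si](CC)(CC)CC)[C@@H](O[Si](C)(C)C(C)(C)C)CC[C@@]2(C)[C@H]1Cc1c(OC)oc(C)c(C(=O)OC)c1=O | intermediate
34 | tertiary alcohol: side-chain hydroxyl free, 3β-OTBS kept | C=C1CC[C@H]2[C@@](C)(CCC(C)(C)O)[C@@H](O[Si](C)(C)C(C)(C)C)CC[C@@]2(C)[C@H]1Cc1c(OC)oc(C)c(C(=O)OC)c1=O | intermediate
35 | tertiary formate: side-chain formate, 3β-OTBS kept | C=C1CC[C@H]2[C@@](C)(CCC(C)(C)OC=O)[C@@H](O[Si](C)(C)C(C)(C)C)CC[C@@]2(C)[C@H]1Cc1c(OC)oc(C)c(C(=O)OC)c1=O | intermediate
36 | CNP0292250.1 | C=C1CC[C@H]2[C@@](C)(CCC(C)(C)OC=O)[C@@H](O)CC[C@@]2(C)[C@H]1Cc1c(OC)oc(C)c(C(=O)OC)c1=O | target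

Total step count: 25. Longest linear sequence: 24 steps (steps 1–17 and 19–25, from 3-methylbutane-1,3-diol; 22 of them from (S)-carvone). Step 18 is a one-step side branch.

Steps most likely to fail

1. Step 17. Carbopalladation at the hindered trisubstituted alkene may be slower than the side reactions of the alkenylpalladium, so that the iodide is reduced, or the iodoenone and the product enone oligomerize. The fallback moves the ring closure to the alcohol oxidation level. It sets out from 25: Luche reduction (NaBH4, CeCl3·7H2O, MeOH) gives the 2-iodoallylic alcohol F1, an ordinary electron-neutral alkenyl iodide that is not a Michael acceptor. The same 6-exo cis closure (Pd(OAc)2, PPh3, Ag2CO3, MeCN) then gives the decalin allylic alcohol F2, and Dess–Martin oxidation comes back to the route at 26.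

2. Step 19. The conjugate addition is reversible and may stall, and protonation at C9 may be too unselective, leaving an epimer mixture that equilibration does not resolve. The fallback delivers the C9 hydrogen by a sigmatropic shift instead of by protonation and sets out from 26.
   - Corey–Chaykovsky epoxidation ([Me3S]I, KN(SiMe3)2, THF, 0 °C) gives the spiro vinyl epoxide F3.
   - Tsuji–Trost opening with 29 (Pd(PPh3)4, THF) should attack the unhindered allyl terminus C11 and give the hydroxymethyl alkene F4, with a C8=C9 double bond.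
   - Methyl triflate (one equivalent, as in step 20) gives the methoxypyranone F5.
   - Hydrogenation (H2, Pd/C) saturates C1=C2 and leaves the tetrasubstituted alkene, giving F6.
   - Mitsunobu reaction with 2-nitrobenzenesulfonylhydrazide (PPh3, diethyl azodicarboxylate, THF, −30 °C to rt) forms the sulfonylhydrazine F7, which loses the sulfinic acid to the allylic diazene F8.
   - Retro-ene loss of N2 from F8 places hydrogen on C9 and forms the C8 methylene in one event. It comes back to the route at 33 and makes step 22 unnecessary.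

3. Step 12. Hydride may be transferred to C1, giving the tetrasubstituted C5=C10 alkene, or the allylpalladium may lose a β-hydrogen to a diene. The fallback replaces the metal hydride by a concerted hydrogen shift and sets out from 17. Mitsunobu reaction with 2-nitrobenzenesulfonylhydrazide (PPh3, diethyl azodicarboxylate, N-methylmorpholine, THF, −30 °C to rt) inverts C1 and gives the sulfonylhydrazine F9. Loss of the sulfinic acid gives the 1α allylic diazene F10, whose suprafacial retro-ene rearrangement can only place hydrogen on the α face of C5 and the alkene at C1=C10. It comes back to the route at 19 and makes step 11 unnecessary.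

Further compounds
F1 | step 17 | 2-iodoallylic alcohol from 25, C8 carbinol epimers | C=C(I)C(O)CC[C@H]1[C@@](C)(CCC(C)(C)O[Si](CC)(CC)CC)[C@@H](O[Si](C)(C)C(C)(C)C)CC=C1C
F2 | step 17 | decalin allylic alcohol: C8 carbinol analogue of 26, C8 epimers | OC1CC[C@H]2[C@@](C)(CCC(C)(C)O[Si](CC)(CC)CC)[C@@H](O[Si](C)(C)C(C)(C)C)C=C[C@@]2(C)C1=C
F3 | step 19 | spiro vinyl epoxide: C8 oxirane of 26, C8 epimers | C1OC12CC[C@H]3[C@@](C)(CCC(C)(C)O[Si](CC)(CC)CC)[C@@H](O[Si](C)(C)C(C)(C)C)C=C[C@@]3(C)C2=C
F4 | step 19 | hydroxymethyl alkene: C8=C9 alkene with C8 hydroxymethyl and the hydroxypyranone on C11 | OCC=1CC[C@H]2[C@@](C)(CCC(C)(C)O[Si](CC)(CC)CC)[C@@H](O[Si](C)(C)C(C)(C)C)C=C[C@@]2(C)C1CC1=C(O)C(C(=O)OC)=C(C)OC1=O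
F5 | step 19 | methoxypyranone from F4 | OCC=1CC[C@H]2[C@@](C)(CCC(C)(C)O[Si](CC)(CC)CC)[C@@H](O[Si](C)(C)C(C)(C)C)C=C[C@@]2(C)C1Cc1c(OC)oc(C)c(C(=O)OC)c1=O
F6 | step 19 | C1–C2 saturated analogue of F5 | OCC=1CC[C@H]2[C@@](C)(CCC(C)(C)O[Si](CC)(CC)CC)[C@@H](O[Si](C)(C)C(C)(C)C)CC[C@@]2(C)C1Cc1c(OC)oc(C)c(C(=O)OC)c1=O
F7 | step 19 | sulfonylhydrazine: N-allyl-N-(2-nitrobenzenesulfonyl)hydrazine from F6 | NN(CC=1CC[C@H]2[C@@](C)(CCC(C)(C)O[Si](CC)(CC)CC)[C@@H](O[Si](C)(C)C(C)(C)C)CC[C@@]2(C)C1Cc1c(OC)oc(C)c(C(=O)OC)c1=O)S(=O)(=O)c1ccccc1[N+](=O)[O-]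
F8 | step 19 | allylic diazene from F7 | N=NCC=1CC[C@H]2[C@@](C)(CCC(C)(C)O[Si](CC)(CC)CC)[C@@H](O[Si](C)(C)C(C)(C)C)CC[C@@]2(C)C1Cc1c(OC)oc(C)c(C(=O)OC)c1=O
F9 | step 12 | sulfonylhydrazine: 1α N-(2-nitrobenzenesulfonyl)hydrazine from 17 | CC1=C(CCC2OCCO2)[C@@](C)(CCC(C)(C)O[Si](CC)(CC)CC)[C@@H](O[Si](C)(C)C(C)(C)C)C[C@@H]1N(N)S(=O)(=O)c1ccccc1[N+](=O)[O-]
F10 | step 12 | 1α allylic diazene from F9 | CC1=C(CCC2OCCO2)[C@@](C)(CCC(C)(C)O[Si](CC)(CC)CC)[C@@H](O[Si](C)(C)C(C)(C)C)C[C@@H]1N=N
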